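I started from a leftover: 52% of the substrate charge still stood in the east run at 4.00 min.

| flask | substrate | reagent | catalyst | remark | time |
|---|---|---|---|---|---|
| east | 1.5 M | 1.2 M | 75 mM | run made earlier |  |
| north | 1.5 M | 1.2 M | 300 mM | run made earlier |  |
| south-east | 3 M | 1.2 M | 150 mM | run made earlier |  |
| flask | 1.5 M | 1.20 M | 150 mM |  | 4.0 min |

| run | time / min | target / % | substrate / % | isomer of the product / % |
|---|---|---|---|---|
| east | 1.33 | 27 | 57 | 15 |
| east | 2.50 | 28 | 53 | 19 |
| east | 4.00 | 31 | 52 | 20 |
| east | 5.00 | 25 | 50 | 21 |
| north | 1.33 | 19 | 67 | 10 |
| north | 2.50 | 21 | 60 | 17 |
| north | 4.00 | 25 | 56 | 19 |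
| north | 5.00 | 22 | 56 | 27 |
| south-east | 0.417 | 11 | 81 | 5 |
| south-east | 0.833 | 15 | 75 | 7 |
| south-east | 2.00 | 18 | 72 | 13 |
| south-east | 5.00 | 12 | 66 | 16 |

(readings scatter by 2 percentage points)

* target present at 4.0 min, in percent of the substrate charged
* substrate present at 4.0 min, in percent of the substrate charged
* isomer of the product present at 4.0 min, in percent of the substrate charged

I read the runs from the quickest event to the slowest.

Step one. My guess was that each catalyst holds one reagent before the first reading. The north run, with more catalyst than the east run, kept more substrate at 4.00 min: 56% against 52%, each reading good to 2 percentage points.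

Step two. Substrate fell early. The east run held 57% at 1.33 min and 50% at 5.00 min.

Step three. Target fell late. In the south-east run it went from 18% at 2.00 min to 12% at 5.00 min, while isomer of the product rose from 13% to 16%.

Step four. In the flask, reagent is the limiting reagent. Reagent minus catalyst, over substrate charged, gave 70.0%. This is my reagent room: the reagent free to turn once catalyst has taken its full share, as a fraction of the substrate charge. If catalyst holds that full share and each substrate used takes one reagent, free reagent is the room minus the substrate used.

Step five. The flask's catalyst lies a third of the way from the east run to the north run. From those two single readings, at 4.0 min, I estimated 53.3% substrate left, 46.7% in target and isomer of the product together, and free reagent at 29.2% of its own charge.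

The forecast gave target 26%, substrate 54% and isomer of the product 20%: “Interpolating on log catalyst”, whereas my line was straight in catalyst and gave the substrate figure of step five.

The flask gave target 26.4%, substrate 52.4% and isomer of the product 21.2%.

    substrate + reagent ⇌ target (K = 1.40 /M, k = 0.00690 /M/s)
    substrate + reagent ⇌ isomer of the product (K = 2.60 /M, k = 0.00270 /M/s)
    target + catalyst ⇌ isomer of the product + catalyst, rate k3*[catalyst]*[target] forward; the back reaction follows from the equilibrium constant (k = 0.0600 /M/s)
    reagent + catalyst ⇌ idle complex, settled at all times (K = 27.0 /M)

In the flask, the step to target had 95% of its turnover up to 4.0 min behind it at 2.00 min, with reagent at 36.4% of its own charge. The turning of target into isomer of the product reached half of its turnover up to 4.0 min later, at 2.41 min. At 4.00 min the room gives free reagent at 28.0% of its own charge; the flask holds 29.2%, with idle complex at 90.4% of the catalyst. In the neighbour flask with 2.0 M reagent the room is 123%, and 31.3% substrate left gives free reagent at 41.0% of its own charge. That computed flask holds 41.3%.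

(All runs stem from a simulated flask with constants of no real substance; noise was put on by code.)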